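## Retrosynthetic overview

1. Target 16 (macrophorin D) ⇒ macrophorin A (14) + 3-hydroxy-3-methylglutaric anhydride (15). The ester bond is made last by a catalyst-controlled desymmetrising ring-opening that sets the (3S) centre.
2. 14 ⇒ epoxyquinone 13 ⇒ epoxy monoketal 12 ⇒ dienone monoketal 11. The carbinol comes from a hydroxyl-directed reduction and the oxirane from a face-selective nucleophilic epoxidation.
3. Key bond C11–C1′ (11 ⇒ 9 + 4): albicanylzinc iodide (C11 as nucleophile) attacks the α-carbon of an unprotected α-iodo quinone monoketal. That α-carbon reacts as an α-keto vinyl cation (enolonium equivalent), and the ring is already at the quinone oxidation level.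
4. 9 ⇐ (+)-sclareolide (lactone excised by alkoxy-radical β-scission, then exocyclic dehydration); 4 ⇐ 5-hydroxy-2-methoxybenzaldehyde (reduction, oxidative dearomatisation, α-iodination).
5. Ring order: the decalin (rings A and B) is bought with sclareolide; the six-membered quinol ring comes from the arene by dearomatisation; the oxirane is the only ring closed during the synthesis (step 9).

Assumption: the target is macrophorin D as drawn; in the two reagent-controlled steps (9 and 12) no sense of induction is known for these exact substrates, so the reagent enantiomer named is the one expected by analogy, and its antipode (D-tartrate; quinine-series catalyst) is used if the observed sense is opposite.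

Locants and shorthand: C11 is the CH2 linking the decalin to the ring. Ring carbons are C1′ (quaternary oxirane C), C2′ (oxirane CH), C3′ (carbinol), C4′ (C bearing CH2O), C5′ (=CH) and C6′ (C=O). "Albicanyl" = [(1S,4aS,8aS)-5,5,8a-trimethyl-2-methylidenedecahydronaphthalen-1-yl]methyl (drim-8(12)-en-11-yl; 5α-H, 9α-H, 10β-CH3).

## Route

Step 1
Reactants: 1 5-hydroxy-2-methoxybenzaldehyde
Product: 2 3-(hydroxymethyl)-4-methoxyphenol
Conditions: NaBH4 (1.0 equiv), MeOH, 0 °C
Reagents that add atoms: none
Why: Borohydride reduction of the aryl aldehyde to the benzylic alcohol, with no stereocentre involved.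

Step 2
Reactants: 2 3-(hydroxymethyl)-4-methoxyphenol
Product: 3 3-(hydroxymethyl)-4,4-dimethoxycyclohexa-2,5-dien-1-one
Conditions: PhI(OAc)2 (1.1 equiv), MeOH, 0 °C
Reagents that add atoms: methanol, SMILES CO
Why: Oxidative dearomatisation of a para-methoxyphenol by a λ3-iodane with methanol capture at the para carbon gives the quinone monoketal, placing the carbonyl at the former phenol carbon and the ketal next to the CH2OH-bearing carbon without regiochemical ambiguity.

Step 3
Reactants: 3 3-(hydroxymethyl)-4,4-dimethoxycyclohexa-2,5-dien-1-one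
Product: 4 5-(hydroxymethyl)-2-iodo-4,4-dimethoxycyclohexa-2,5-dien-1-one
Conditions: I2 (1.5 equiv), pyridine, CH2Cl2, 0 → 25 °C
Reagents that add atoms: iodine, SMILES II
Why: Johnson-type α-iodination of an enone (pyridine adds to the β-carbon, the enolate is iodinated, pyridine is expelled) occurs only on the enone arm whose β-carbon is less substituted, so iodine enters at C1′, remote from the CH2OH-bearing alkene.

Step 4
Reactants: 5 (+)-sclareolide
Product: 6 sclareolide lactol (3aR,5aS,9aS,9bR)-3a,6,6,9a-tetramethyldodecahydronaphtho[2,1-b]furan-2-ol (both anomers)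
Conditions: i-Bu2AlH (1.1 equiv), CH2Cl2, −78 °C; aq KNaC4H4O6 work-up
Reagents that add atoms: none
Why: Half-reduction of the γ-lactone to the lactol at low temperature, leaving all four ring stereocentres untouched.

Step 5
Reactants: 6 sclareolide lactol
Product: 7 (1R,2R,4aS,8aS)-1-(iodomethyl)-2,5,5,8a-tetramethyldecahydronaphthalen-2-yl formate (11-iododrimane-8α-yl formate)
Conditions: PhI(OAc)2 (1.2 equiv), I2 (1.0 equiv), cyclohexane, hν (tungsten lamp), 25 °C
Reagents that add atoms: iodine, SMILES II
Why: Suárez alkoxy-radical β-fragmentation cleaves the C11–C12 bond of the lactol, leaving C12 on the C8 oxygen as a formate while the primary C11 radical is trapped by iodine; C8 and C9 keep their configuration.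

Step 6
Reactants: 7 11-iododrimane-8α-yl formate
Product: 8 (1R,2R,4aS,8aS)-1-(iodomethyl)-2,5,5,8a-tetramethyldecahydronaphthalen-2-ol
Conditions: Et3N (0.3 equiv), MeOH, 25 °C
Reagents that add atoms: none
Why: Amine-catalysed transesterification removes the very labile formate as methyl formate under conditions too weakly basic for oxetane closure or Grob fragmentation of the 1,3-iodohydrin.

Step 7
Reactants: 8 11-iododrimane-8α-ol
Product: 9 albicanyl iodide (1S,4aS,8aS)-1-(iodomethyl)-5,5,8a-trimethyl-2-methylidenedecahydronaphthalene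
Conditions: SOCl2 (1.5 equiv), pyridine (4 equiv), CH2Cl2, −78 °C; chromatography on AgNO3-impregnated SiO2
Reagents that add atoms: none
Why: Dehydration of the tertiary alcohol after O-sulfinylation by SOCl2 is an E2 process in which the equatorial 8α leaving group has no antiperiplanar ring hydrogen, so a proton is lost from the C8 methyl group and the exocyclic 8(12)-alkene is the main product (minor endocyclic isomers are removed on the silver-loaded column).

Step 8
Reactants: 9 albicanyl iodide; 4 5-(hydroxymethyl)-2-iodo-4,4-dimethoxycyclohexa-2,5-dien-1-one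
Product: 11 2-albicanyl-5-(hydroxymethyl)-4,4-dimethoxycyclohexa-2,5-dien-1-one, via albicanylzinc iodide 10 (not isolated)
Conditions: 9 (1.4 equiv), Zn dust (3 equiv, activated with BrCH2CH2Br and Me3SiCl), LiCl (1.5 equiv), THF, 40 °C; then added over 1 h to 4 (1.0 equiv), Pd(OAc)2 (5 mol %), SPhos (2-dicyclohexylphosphino-2′,6′-dimethoxybiphenyl, 10 mol %), THF, 0 → 25 °C
Reagents that add atoms: none
Why: Negishi sp3–sp2 coupling in which the ketone α-carbon C1′, as its vinyl iodide, is the electrophile (α-keto vinyl cation, an enolonium equivalent) and the normally electrophilic C11 is the nucleophile; oxidative addition to zerovalent palladium and coupling with the SPhos catalyst outpace protonolysis by the free primary alcohol and β-hydride loss, and no stereocentre is formed or disturbed.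

Step 9
Reactants: 11 2-albicanyl-5-(hydroxymethyl)-4,4-dimethoxycyclohexa-2,5-dien-1-one
Product: 12 (1R,6S)-1-albicanyl-4-(hydroxymethyl)-5,5-dimethoxy-7-oxabicyclo[4.1.0]hept-3-en-2-one
Conditions: Ph3COOH (2 equiv), NaN(SiMe3)2 (3 equiv), L-(+)-diisopropyl tartrate (1.2 equiv), 4 Å molecular sieves, toluene, −78 → −40 °C; aq NH4Cl quench
Reagents that add atoms: trityl hydroperoxide, SMILES OOC(c1ccccc1)(c1ccccc1)c1ccccc1
Why: Tartrate-mediated nucleophilic (Weitz–Scheffer) epoxidation: the peroxide anion adds to C2′, the less substituted β-carbon (the other enone arm is β,β-disubstituted), while the sodium alkoxide of the CH2OH group anchors the chiral tartrate–peroxide aggregate so that oxygen is delivered to one face, setting C1′ and C2′ together on ring closure.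

Step 10
Reactants: 12 epoxy monoketal
Product: 13 (1R,6S)-1-albicanyl-4-(hydroxymethyl)-7-oxabicyclo[4.1.0]hept-3-ene-2,5-dione (4′-oxomacrophorin A)
Conditions: 48% aq HF, MeCN, 0 → 25 °C
Reagents that add atoms: water, SMILES O
Why: Acid-catalysed hydrolysis of the dimethyl ketal to the ene-dione under conditions that the α-keto oxirane and the 1,1-disubstituted alkene tolerate, with no change at any stereocentre.

Step 11
Reactants: 13 4′-oxomacrophorin A
Product: 14 macrophorin A (1R,5R,6R)-1-albicanyl-5-hydroxy-4-(hydroxymethyl)-7-oxabicyclo[4.1.0]hept-3-en-2-one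
Conditions: Me4NBH(OAc)3 (3 equiv), MeCN/AcOH 1:1, −30 °C
Reagents that add atoms: none
Why: Hydroxyl-directed triacetoxyborohydride reduction (Saksena–Evans type): after ligand exchange at the CH2OH group, hydride is delivered through a six-membered transition state only to the adjacent C3′ carbonyl (the C6′ carbonyl is remote and flanked by the quaternary oxirane carbon), and attack anti to the oxirane C–O bond gives the alcohol cis to the oxirane oxygen (3′R).

Step 12
Reactants: 14 macrophorin A; 15 3-hydroxy-3-methylglutaric anhydride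
Product: 16 macrophorin D (target)
Conditions: 15 (2 equiv), 9-amino-9-deoxy-epi-quinidine N-[3,5-bis(trifluoromethyl)phenyl]thiourea (20 mol %), t-BuOMe, −20 °C; NaH2PO4 buffer (pH 3) work-up
Reagents that add atoms: none
Why: Proposed new method: desymmetrising alcoholysis of a prochiral glutaric anhydride, known with bifunctional cinchona thioureas for 3-substituted glutaric anhydrides and simple alcohols, is extended here to the 3-hydroxy-3-methyl anhydride and a complex primary allylic alcohol — the thiourea binds one anhydride carbonyl (helped by the 3-OH), the quinuclidine activates the primary hydroxyl of 14 (the hindered secondary hydroxyl does not compete), and attack on one enantiotopic carbonyl sets the (3S) centre.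

## Compound list

1 | 5-hydroxy-2-methoxybenzaldehyde | COc1ccc(O)cc1C=O | starting material
2 | 3-(hydroxymethyl)-4-methoxyphenol | COc1ccc(O)cc1CO | intermediate
3 | 3-(hydroxymethyl)-4,4-dimethoxycyclohexa-2,5-dien-1-one | COC1(OC)C=CC(=O)C=C1CO | intermediate
4 | 5-(hydroxymethyl)-2-iodo-4,4-dimethoxycyclohexa-2,5-dien-1-one | COC1(OC)C=C(I)C(=O)C=C1CO | intermediate
5 | (+)-sclareolide, (3aR,5aS,9aS,9bR)-3a,6,6,9a-tetramethyldecahydronaphtho[2,1-b]furan-2(1H)-one | C[C@]12CCCC([C@@H]1CC[C@@]3([C@@H]2CC(=O)O3)C)(C)C | starting material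
6 | sclareolide lactol, (3aR,5aS,9aS,9bR)-3a,6,6,9a-tetramethyldodecahydronaphtho[2,1-b]furan-2-ol (both anomers) | C[C@]12CCCC([C@@H]1CC[C@@]3([C@@H]2CC(O)O3)C)(C)C | intermediate
7 | (1R,2R,4aS,8aS)-1-(iodomethyl)-2,5,5,8a-tetramethyldecahydronaphthalen-2-yl formate (11-iododrimane-8α-yl formate) | C[C@]12CCCC([C@@H]1CC[C@@](OC=O)([C@@H]2CI)C)(C)C | intermediate
8 | (1R,2R,4aS,8aS)-1-(iodomethyl)-2,5,5,8a-tetramethyldecahydronaphthalen-2-ol (11-iododrimane-8α-ol) | C[C@]12CCCC([C@@H]1CC[C@@](O)([C@@H]2CI)C)(C)C | intermediate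
9 | albicanyl iodide, (1S,4aS,8aS)-1-(iodomethyl)-5,5,8a-trimethyl-2-methylidenedecahydronaphthalene | C=C1CC[C@H]2C(C)(C)CCC[C@]2(C)[C@H]1CI | intermediate
10 | albicanylzinc iodide, {[(1S,4aS,8aS)-5,5,8a-trimethyl-2-methylidenedecahydronaphthalen-1-yl]methyl}zinc iodide (LiCl complex in THF, not isolated) | C=C1CC[C@H]2C(C)(C)CCC[C@]2(C)[C@H]1C[Zn]I | intermediate
11 | 5-(hydroxymethyl)-4,4-dimethoxy-2-{[(1S,4aS,8aS)-5,5,8a-trimethyl-2-methylidenedecahydronaphthalen-1-yl]methyl}cyclohexa-2,5-dien-1-one | C=C1CC[C@H]2C(C)(C)CCC[C@]2(C)[C@H]1CC1=CC(OC)(OC)C(CO)=CC1=O | intermediate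
12 | (1R,6S)-4-(hydroxymethyl)-5,5-dimethoxy-1-{[(1S,4aS,8aS)-5,5,8a-trimethyl-2-methylidenedecahydronaphthalen-1-yl]methyl}-7-oxabicyclo[4.1.0]hept-3-en-2-one | C=C1CC[C@H]2C(C)(C)CCC[C@]2(C)[C@H]1C[C@@]12O[C@@H]1C(OC)(OC)C(CO)=CC2=O | intermediate
13 | 4′-oxomacrophorin A, (1R,6S)-4-(hydroxymethyl)-1-{[(1S,4aS,8aS)-5,5,8a-trimethyl-2-methylidenedecahydronaphthalen-1-yl]methyl}-7-oxabicyclo[4.1.0]hept-3-ene-2,5-dione | C=C1CC[C@H]2C(C)(C)CCC[C@]2(C)[C@H]1C[C@@]12O[C@@H]1C(=O)C(CO)=CC2=O | intermediate
14 | macrophorin A, (1R,5R,6R)-5-hydroxy-4-(hydroxymethyl)-1-{[(1S,4aS,8aS)-5,5,8a-trimethyl-2-methylidenedecahydronaphthalen-1-yl]methyl}-7-oxabicyclo[4.1.0]hept-3-en-2-one (OH cis to the oxirane oxygen) | C=C1CC[C@H]2C(C)(C)CCC[C@]2(C)[C@H]1C[C@@]12O[C@@H]1[C@H](O)C(CO)=CC2=O | intermediate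
15 | 3-hydroxy-3-methylglutaric anhydride (4-hydroxy-4-methyloxane-2,6-dione) | CC1(O)CC(=O)OC(=O)C1 | starting material
16 | macrophorin D, (3S)-3-hydroxy-5-{[(1R,5R,6R)-5-hydroxy-2-oxo-1-{[(1S,4aS,8aS)-5,5,8a-trimethyl-2-methylidenedecahydronaphthalen-1-yl]methyl}-7-oxabicyclo[4.1.0]hept-3-en-4-yl]methoxy}-3-methyl-5-oxopentanoic acid | C=C1CC[C@H]2C(C)(C)CCC[C@]2(C)[C@H]1C[C@@]12O[C@@H]1[C@H](O)C(COC(=O)C[C@@](C)(O)CC(=O)O)=CC2=O | target

## Totals

Total step count: 12 (ring piece 3, drimane piece 4, union and end-game 5).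
Longest linear sequence: 9 steps (steps 4–12, from (+)-sclareolide).

## Steps most likely to fail, with fallbacks

Step 8 (coupling of 10 with 4). The electrophile is a cross-conjugated, Lewis-acid-sensitive dienone ketal with a free hydroxyl, and the zinc reagent is β-branched. Protonolysis, ketal ionisation by ZnI2 or slow transmetalation could each erode the yield. The fallback sets out from 2 and from 9 (through 10) and comes back at 11. Phenol 2 is iodinated ortho to the hydroxyl (N-iodosuccinimide, MeCN, 0 °C) to 5-(hydroxymethyl)-2-iodo-4-methoxyphenol F1. Both hydroxyls are silylated (t-BuMe2SiCl, imidazole, DMF) to the bis(tert-butyldimethylsilyl) ether F2. F2 is coupled with 10 under the same Pd(OAc)2/SPhos conditions, now as an ordinary aryl iodide with no dienone, ketal or free OH, to give the albicanyl-substituted arene F3. Bu4NF in THF frees the phenol and the benzylic alcohol to give the phenol diol F4, and PhI(OAc)2 in MeOH dearomatises F4 to 11.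

Step 9 (face selectivity of the epoxidation). The remote decalin gives little inherent bias, so the result rests on the tartrate aggregate, whose sense with this substrate is untested. The fallback sets out from 11 and comes back at 13. The dimethyl ketal of 11 is exchanged for the C2-symmetric ketal of (2R,4R)-pentane-2,4-diol (pyridinium p-toluenesulfonate, benzene, 60 °C) to give the chiral spiroketal dienone F5. Its axial methyl group blocks one face of the dienone, so Ph3COOH/KN(SiMe3)2 in THF at −78 °C gives the epoxy spiroketal F6 under auxiliary control (the (2S,4S)-diol is taken if the other face is required). Acid hydrolysis of the ketal (aq HF, MeCN, longer time) gives 13.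

Step 12 (desymmetrising acylation). Discrimination between methyl and hydroxyl at C3 of the anhydride by the catalyst is unprecedented, so the selectivity may be low or its sense reversed. The fallback sets out from 14 and purchased (R)-mevalonolactone (dearer than the other starting materials, but needed only in milligram amounts) and comes back at 16. The lactone is opened with KOH and the potassium carboxylate alkylated with allyl bromide in DMF to allyl (3R)-3,5-dihydroxy-3-methylpentanoate F7. 2,2,6,6-Tetramethylpiperidin-1-oxyl (cat.)/PhI(OAc)2 in MeCN–H2O oxidises the primary alcohol to (3R)-3-hydroxy-3-methyl-5-oxo-5-(prop-2-en-1-yloxy)pentanoic acid F8, whose stereocentre comes unchanged from the chiral pool. Carbodiimide coupling (EDC·HCl, 4-(dimethylamino)pyridine cat., CH2Cl2, 0 °C) with the primary hydroxyl of 14 gives macrophorin D allyl ester F9. Pd(PPh3)4/morpholine in THF removes the allyl group to give 16. Because the carboxyl freed last is the original mevalonate carboxyl, the glutarate centre is necessarily (3S).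

Further compounds

F1 | step 8 | 5-(hydroxymethyl)-2-iodo-4-methoxyphenol | COc1cc(I)c(O)cc1CO
F2 | step 8 | tert-butyl{[4-(tert-butyldimethylsilyloxy)-5-iodo-2-methoxyphenyl]methoxy}dimethylsilane (bis-silyl ether of F1) | COc1cc(I)c(O[Si](C)(C)C(C)(C)C)cc1CO[Si](C)(C)C(C)(C)C
F3 | step 8 | bis(tert-butyldimethylsilyl) ether of 5-(hydroxymethyl)-4-methoxy-2-{[(1S,4aS,8aS)-5,5,8a-trimethyl-2-methylidenedecahydronaphthalen-1-yl]methyl}phenol | C=C1CC[C@H]2C(C)(C)CCC[C@]2(C)[C@H]1Cc1cc(OC)c(CO[Si](C)(C)C(C)(C)C)cc1O[Si](C)(C)C(C)(C)C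
F4 | step 8 | 5-(hydroxymethyl)-4-methoxy-2-{[(1S,4aS,8aS)-5,5,8a-trimethyl-2-methylidenedecahydronaphthalen-1-yl]methyl}phenol | C=C1CC[C@H]2C(C)(C)CCC[C@]2(C)[C@H]1Cc1cc(OC)c(CO)cc1O
F5 | step 9 | 5-(hydroxymethyl)-2-{[(1S,4aS,8aS)-5,5,8a-trimethyl-2-methylidenedecahydronaphthalen-1-yl]methyl}cyclohexa-2,5-dien-1-one 4-[(2R,4R)-pentane-2,4-diyl ketal] | C=C1CC[C@H]2C(C)(C)CCC[C@]2(C)[C@H]1CC1=CC2(O[C@H](C)C[C@@H](C)O2)C(CO)=CC1=O
F6 | step 9 | (1R,6S)-4-(hydroxymethyl)-1-{[(1S,4aS,8aS)-5,5,8a-trimethyl-2-methylidenedecahydronaphthalen-1-yl]methyl}-7-oxabicyclo[4.1.0]hept-3-ene-2,5-dione 5-[(2R,4R)-pentane-2,4-diyl ketal] | C=C1CC[C@H]2C(C)(C)CCC[C@]2(C)[C@H]1C[C@@]12O[C@@H]1C1(O[C@H](C)C[C@@H](C)O1)C(CO)=CC2=O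
F7 | step 12 | allyl (3R)-3,5-dihydroxy-3-methylpentanoate | C[C@@](CC(=O)OCC=C)(O)CCO
F8 | step 12 | (3R)-3-hydroxy-3-methyl-5-oxo-5-(prop-2-en-1-yloxy)pentanoic acid | C[C@@](CC(=O)OCC=C)(O)CC(=O)O
F9 | step 12 | macrophorin D allyl ester (prop-2-en-1-yl ester of 16 at the free carboxyl) | C=C1CC[C@H]2C(C)(C)CCC[C@]2(C)[C@H]1C[C@@]12O[C@@H]1[C@H](O)C(COC(=O)C[C@@](C)(O)CC(=O)OCC=C)=CC2=O
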